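(The readings were generated by integration on assumed constants, and the scatter is random.)

A share read at the first sampling looks safe to carry back to the start, but it can mislead where charged material is missing from the readings. The flask asked about is the south run continued.

| flask | starting material | remark | time |
|---|---|---|---|
| south | 1 M | the very flask that is asked about, followed so far |  |
| south-west | 2 M | run made earlier |  |
| flask | 1.0 M |  | 3.0 min |

| run | time / s | isomer of the product A / % | target / % | starting material / % |
|---|---|---|---|---|
| south | 10.0 | 5.9 | 1.9 | 82.2 |
| south | 12.0 | 7.0 | 3.1 | 78.4 |
| south | 20.0 | 11.6 | 4.7 | 67.9 |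
| south | 40.0 | 21.3 | 8.5 | 46.9 |
| south-west | 10.0 | 5.9 | 2.2 | 82.2 |
| south-west | 15.0 | 9.6 | 4.4 | 74.2 |
| south-west | 25.0 | 14.4 | 5.0 | 60.8 |
| south-west | 40.0 | 20.8 | 8.6 | 47.4 |
| south-west | 60.0 | 25.5 | 11.5 | 33.0 |
| south-west | 80.0 | 29.7 | 13.9 | 25.7 |

(readings scatter by 0.5 percentage points)

* share of isomer of the product A in isomer of the product A plus target at 3.0 s
* share of isomer of the product A in isomer of the product A plus target at 25 s
* share of isomer of the product A in isomer of the product A plus target at 3.0 min
* which of isomer of the product A and target there is more of at 3.0 min

- a reading or a percentage of target counts all its forms, free or not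

At 40.0 s the south and south-west runs agree within the scatter (isomer of the product A 21.3% against 20.8%), so the longer south-west run is taken here to stand in for the later south flask. Over its first 10.0 s, isomer of the product A gains 0.00590 s⁻¹ of the charge and target 0.00220 s⁻¹. Between 40.0 s and 80.0 s these rates are 0.00222 s⁻¹ and 0.00133 s⁻¹. Starting material between the two windows falls by a factor of 2.49. The isomer's rate falls by 2.65, close to that. Target's falls by 1.66, but that factor hangs on one small reading of 2.2% with a scatter of 0.5 percentage points, so it is a loose reading.

This accumulated slowing is carried by the late gain share (the instantaneous selectivity): the isomer's part of what isomer and target gain together between 40.0 s and 80.0 s, read as 62.7%. The share standing at 80.0 s is 68.1%, higher, so further gains pull it down. Midway gives 65.4% as the reckoned share at 3.0 min, with the isomer expected ahead from the lead it holds at 80.0 s, 29.7% against 13.9% of target.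

At 25 s the south readings bracket the share: 71.2% at 20.0 s, 71.5% at 40.0 s. Earlier, the unseen part of the south-west run over isomer falls from 1.64 at 10.0 s to 1.03 at 80.0 s. The isomer thus trails the unseen material, and its share at 3.0 s should lie below the 72.8% of the first reading.

The forecast gave 76%, 73% and 59% with isomer of the product A ahead, in its words “Extrapolating gives about 41% isomer and 30% target at 180 s”, lower at the end than the reckoning here and higher at the start.

The flask gives 51.5%, 71.0% and 64.0%, with isomer of the product A ahead, 32.8% against 18.4%.

    isomer of the product A ⇌ isomer of the product B (K = 1.10, k = 0.180 s⁻¹)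
    target ⇌ isomer of the product A (K = 2.70, k = 0.00120 s⁻¹)
    crystals ⇌ target, rate k3*(cs3 - [target]) while solid is left; crystals form when [target] > cs3 (solubility = 14.0 mM, k = 1.50 s⁻¹)
    starting material ⇌ target (K = 0.990, k = 0.00300 s⁻¹)
    isomer of the product B ⇌ starting material (k = 0.00600 s⁻¹)

The forward passing of isomer of the product A into isomer of the product B has a half-life of 0.064 min at 3.00 min, short against 3.0 min. The flask then holds 32.8% of the first isomer and 36.2% of the second, and the share stands 1.3 points above the late gain share. The neighbour charged 0.25 M, below both runs, is placed by the same reckoning between 62.7% and 68.1%, midway 65.4%. Computed, its share is 68.1%, with target 15.8%, crystals 10.2% counted in.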